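## The problem

The target 10 is a flavone: a benzene ring A fused to a 4-pyranone ring C along C4a–C8a, with a 2,3-dimethoxyphenyl ring B on C2. It has no stereocentre, so the task is one of connectivity and of telling six oxygen substituents apart. Ring A is fully substituted, with hydroxyls at C5 and C7 alternating with methoxyls at C6 and C8, and ring B carries two more methoxyls. No late demethylation can be trusted to pick two of six ethers, so the C5 and C7 oxygens must travel in a form other than methyl. The pentaoxygenated ring A is very electron-rich: as a free polyphenol under base and air it drifts towards quinones, an ether on the C5 oxygen (peri to C4=O) is unusually acid-labile, and the C2=C3 bond can be over-reduced. The bridge C2–C3–C4 has to be built between ring B and a crowded, hexasubstituted ring A, and ring C then closed through O1–C2. C2 is bonded only to C3, O1 and C1', so it is an acyl carbon that can be delivered as carbon monoxide between a ring B aryl halide and the methyl carbon (the future C3) of a ring A acetophenone. In addition, the ring A oxygen pattern is symmetric about the C4a–C7 axis until ring C is closed, so the ketone can come from symmetric phloroacetophenone and either ortho hydroxyl can serve as O1.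

## Retrosynthesis

**10 to 9.** The last cut is at the two O–CH2Ph bonds, which leads back to the 5,7-di-O-benzyl flavone 9. Benzyl is chosen because it survives the strong base of the coupling and leaves by hydrogenolysis, to which the four methyl ethers are inert. The forward step must cleave two hindered aryl benzyl ethers without reducing C2=C3.

**9 to 8.** Ring C is opened at O1–C2 to the o-hydroxyaryl 1,3-diketone 8. A chalcone precursor would need an oxidation on a very electron-rich substrate, and an ynone precursor would have to choose between six- and five-membered closure. The diketone 8 is already at the oxidation level of the flavone and can only close to the six-membered ring by loss of water. The forward step must cyclodehydrate without stripping the C5 benzyl ether.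

**8 to 5, 6 and 7.** Both carbon–carbon bonds to C2 are cut, C1'–C2 and C2–C3. C2 becomes carbon monoxide 6, ring B the bromide 7, and ring A with C3 and C4 the acetophenone 5. Cutting C2–C3 alone (ester condensation) needs an aroyl chloride and two operations. Cutting C4–C4a would mean acylating a pentaoxygenated benzene. The simplification is large: 6 and 7 are bought, and 5 already holds every ring A oxygen in its final state. The forward reaction must take up CO before the enolate arrives, tolerate the free ortho hydroxyl, and stop at the monoacylated ketone.

**5 to 3 and 4.** Two O–benzyl bonds are cut, leading to the symmetric triol 3 and benzyl bromide 4. The two hydroxyls ortho to the acetyl group of 3 are equivalent, so the product has a single constitution whichever one reacts. The forward step must stop at the bis-ether, which the hydrogen bond of the last hydroxyl to the carbonyl should allow.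

**3 to 2.** The two aryl C–OMe bonds at the ring positions are cut, leading to the dibromide 2. Introducing the methoxyls on the ketone avoids having to acylate a pentaoxygenated benzene that would itself have to be made. The forward step is a copper-catalysed exchange of two bromides flanked by phenoxides, and it must avoid reductive loss of bromine.

**2 to 1.** The two C–Br bonds are cut to commercial 2',4',6'-trihydroxyacetophenone 1, whose only two ring CH positions are the ones to be substituted.

## Roads not taken

**Alternative 1:** Ring A is cut at C8–C8a and brought in whole (C5 to C8) from a squaric acid diester; rings B and C are present beforehand as a 2-arylpyran-4-one. The carbinol 2-tert-butoxy-4-[6-(2,3-dimethoxyphenyl)-4-oxo-4H-pyran-3-yl]-4-hydroxy-3-methoxycyclobut-2-en-1-one A2 would be made by adding a metallated pyranone to the mixed squarate 3-tert-butoxy-4-methoxycyclobut-3-ene-1,2-dione A3. On heating, A2 would open to a dienylketene and undergo 6π-electrocyclisation onto the pyranone CH next to the ring oxygen, giving 7-tert-butoxy-2-(2,3-dimethoxyphenyl)-5,8-dihydroxy-6-methoxy-4H-chromen-4-one A1.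
- Merits: ring A is assembled in one reagent-free thermal step, and the C8 hydroxyl of A1 is unchelated and could be methylated selectively before acid removes the tert-butyl group.
- Weak points: the C6/C7 pattern depends entirely on which carbonyl of A3 is attacked, and a methyl and a tert-butyl vinylogous ester differ too little to guarantee this. The metallated pyranone is a fragile nucleophile that itself takes several steps to make. Two steps still follow the key step.
- Comparison: this road is better at distinguishing the ring A oxygens and avoids both the copper step and the selective benzylation. The chosen plan sets against it a symmetric ring A precursor with no regiochemical question, commodity starting materials and a shorter sequence.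

**Alternative 2:** Ring C is cut at O1–C8a. Anodic two-electron oxidation of the hydroquinone diketone 1-[4-(benzyloxy)-2,5-dihydroxy-3-methoxyphenyl]-3-(2,3-dimethoxyphenyl)propane-1,3-dione A5 would give an acylquinone. Its enol oxygen adds to the unsubstituted quinone carbon, and tautomerisation gives 7-(benzyloxy)-2-(2,3-dimethoxyphenyl)-5,8-dihydroxy-6-methoxy-4H-chromen-4-one A4.
- Merits: no chemical oxidant is needed, the ring A precursor needs one oxygen fewer, and the C8 hydroxyl of A4 is free and unchelated for selective methylation.
- Weak points: A4 is a hydroquinone richer in donors than A5, so over-oxidation at the anode threatens. The alkoxy-substituted quinone carbons can suffer addition–elimination by solvent. The step closes a ring but builds no carbon–carbon bond, so A5 would still need a condensation or carbonylative coupling, on an unsymmetrical ring A ketone that is harder to reach than 3. Methylation and debenzylation then follow.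
- Comparison: this road would be preferable if C5 and C7 had to be differentiated. For this target the chosen plan closes ring C by simple dehydration, because O1 is present from the start, and is several steps shorter.

**Alternative 3:** The cuts are at C4a–C4 and C4–C3, with carbon monoxide becoming C4. The iodide 1,3,5-tris(benzyloxy)-2-iodo-4,6-dimethoxybenzene A7, CO and the alkyne 1-ethynyl-2,3-dimethoxybenzene A8 would combine under PdCl2(PPh3)2 and CuI to the ynone 3-(2,3-dimethoxyphenyl)-1-[2,4,6-tris(benzyloxy)-3,5-dimethoxyphenyl]prop-2-yn-1-one A6. Removal of one ortho benzyl ether and oxa-Michael closure would then lead to 9.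
- Merits: it is equally convergent, needs only an amine base, and the symmetric ring A again makes either ortho ether usable.
- Weak points: palladium must insert into a di-ortho-substituted, very electron-rich iodide, and the resulting 2,6-disubstituted aroyl complex is crowded, so direct alkynylation without CO uptake competes. A7 requires the pentaoxygenated benzene and an iodination, and A8 must be made from the corresponding aldehyde. The debenzylation cannot be a hydrogenolysis because of the alkyne. The closure must favour six- over five-membered ring formation (aurone).
- Comparison: this road is as good in convergence and better in base tolerance. In the chosen plan the metal meets only the small commercial bromide 7, the crowded ring reacts through its remote methyl group, and the diketone can only close to the pyranone.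

Key step: step 4

Assumption: the commercial hydrate of 1 is dried before use, and CO is supplied at about 1 atm from a cylinder or an ex situ generator.

## Route

Step 1
Reactants: 1 2',4',6'-trihydroxyacetophenone [1-(2,4,6-trihydroxyphenyl)ethan-1-one]
Product: 2 1-(3,5-dibromo-2,4,6-trihydroxyphenyl)ethan-1-one
Conditions: Br2 (2.05 equiv), AcOH, 20 °C
Reagents that add atoms: bromine, BrBr
Why: Electrophilic aromatic bromination; the two ring CH positions, each flanked by two hydroxyls, are far more nucleophilic than the acetyl methyl group, so two equivalents of bromine should stop at the ring dibromide.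

Step 2
Reactants: 2 1-(3,5-dibromo-2,4,6-trihydroxyphenyl)ethan-1-one
Product: 3 1-(2,4,6-trihydroxy-3,5-dimethoxyphenyl)ethan-1-one
Conditions: NaOMe (25% in MeOH, 8 equiv), CuBr (0.3 equiv), DMF, 110 °C, N2; then aq. HCl
Reagents that add atoms: sodium methoxide, [Na+].[O-]C
Why: Ullmann-type CuBr-catalysed methoxylation of aryl bromides, a reaction at its best on bromides ortho to a phenoxide; both bromides are exchanged in one operation, and exclusion of air protects the electron-rich triphenoxide.

Step 3
Reactants: 3 1-(2,4,6-trihydroxy-3,5-dimethoxyphenyl)ethan-1-one; 4 benzyl bromide (2.1 equiv)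
Product: 5 1-[4,6-bis(benzyloxy)-2-hydroxy-3,5-dimethoxyphenyl]ethan-1-one
Conditions: K2CO3 (2.2 equiv), acetone, reflux
Reagents that add atoms: none
Why: Williamson ether synthesis under weak base; the para hydroxyl and one of the two equivalent ortho hydroxyls are alkylated, the last hydroxyl is held in a hydrogen bond to the carbonyl and is left alone, and with both ring carbons blocked no C-benzylation can compete.

Step 4
Reactants: 5 1-[4,6-bis(benzyloxy)-2-hydroxy-3,5-dimethoxyphenyl]ethan-1-one; 6 carbon monoxide; 7 1-bromo-2,3-dimethoxybenzene (1.3 equiv)
Product: 8 1-[4,6-bis(benzyloxy)-2-hydroxy-3,5-dimethoxyphenyl]-3-(2,3-dimethoxyphenyl)propane-1,3-dione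
Conditions: Pd(dba)2 (5 mol %), Xantphos (5 mol %), NaN(SiMe3)2 (3.5 equiv), CO (1 atm), 1,4-dioxane, 80 °C; then aq. NH4Cl
Reagents that add atoms: none
Why: Zerovalent palladium (from Pd(dba)2 and Xantphos) adds oxidatively to the C–Br bond of 7, CO inserts to give the 2,3-dimethoxybenzoyl complex of divalent palladium (forming C1'–C2), the sodium enolate of 5, present as the phenoxide–enolate dianion, replaces bromide on the metal, and reductive elimination forms C2–C3 and returns zerovalent palladium. The closest known reaction type is the three-component carbonylative α-arylation of aryl methyl ketones with aryl halides to 1,3-diketones, which has been used on 2-hydroxyacetophenones on the way to flavones. No ring is closed and no stereocentre is formed. Carbonylative rather than direct α-arylation is secured by the wide-bite-angle bisphosphine under a CO atmosphere, where CO insertion into the aryl–palladium bond is faster than enolate transfer. C- versus O-acylation does not matter, because an O-aroyl ester at the ortho phenoxide would be carried to the same diketone by a base-mediated O-to-C acyl shift (Baker–Venkataraman rearrangement). Monoacylation is secured because 8 is deprotonated at once to a stabilised, weakly nucleophilic diketonate, which is why more than three equivalents of base are used. The metal has to activate only the small commercial bromide 7, while the hexasubstituted ring A reacts through its remote methyl group.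

Step 5
Reactants: 8 1-[4,6-bis(benzyloxy)-2-hydroxy-3,5-dimethoxyphenyl]-3-(2,3-dimethoxyphenyl)propane-1,3-dione
Product: 9 5,7-bis(benzyloxy)-2-(2,3-dimethoxyphenyl)-6,8-dimethoxy-4H-chromen-4-one
Conditions: NaOAc, AcOH, 110 °C
Reagents that add atoms: none
Why: Cyclodehydration of an o-hydroxyaryl 1,3-diketone: the phenol adds to the aroyl carbonyl (6-exo-trig) and the hemiketal loses water to the aromatic pyranone, forming O1–C2; buffered acetic acid is used instead of mineral acid to spare the acid-labile benzyl ether on the C5 oxygen.

Step 6
Reactants: 9 5,7-bis(benzyloxy)-2-(2,3-dimethoxyphenyl)-6,8-dimethoxy-4H-chromen-4-one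
Product: 10 2-(2,3-dimethoxyphenyl)-5,7-dihydroxy-6,8-dimethoxy-4H-chromen-4-one (5,7-dihydroxy-6,8,2',3'-tetramethoxyflavone)
Conditions: H2 (1 atm), 10% Pd/C, EtOAc–MeOH, rt
Reagents that add atoms: none
Why: Catalytic hydrogenolysis of aryl benzyl ethers; methyl ethers are inert, and the C2=C3 bond, part of a vinylogous ester, is reduced much more slowly than benzylic C–O bonds are cleaved, so the reaction is stopped after two equivalents of hydrogen are taken up.

## Compound list

1 | 2',4',6'-trihydroxyacetophenone | CC(=O)c1c(O)cc(O)cc1O | starting material
2 | 1-(3,5-dibromo-2,4,6-trihydroxyphenyl)ethan-1-one | CC(=O)c1c(O)c(Br)c(O)c(Br)c1O | intermediate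
3 | 1-(2,4,6-trihydroxy-3,5-dimethoxyphenyl)ethan-1-one | CC(=O)c1c(O)c(OC)c(O)c(OC)c1O | intermediate
4 | benzyl bromide | BrCc1ccccc1 | starting material
5 | 1-[4,6-bis(benzyloxy)-2-hydroxy-3,5-dimethoxyphenyl]ethan-1-one | CC(=O)c1c(O)c(OC)c(OCc2ccccc2)c(OC)c1OCc1ccccc1 | intermediate
6 | carbon monoxide | [C-]#[O+] | starting material
7 | 1-bromo-2,3-dimethoxybenzene | COc1cccc(Br)c1OC | starting material
8 | 1-[4,6-bis(benzyloxy)-2-hydroxy-3,5-dimethoxyphenyl]-3-(2,3-dimethoxyphenyl)propane-1,3-dione | COc1cccc(C(=O)CC(=O)c2c(O)c(OC)c(OCc3ccccc3)c(OC)c2OCc2ccccc2)c1OC | intermediate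
9 | 5,7-bis(benzyloxy)-2-(2,3-dimethoxyphenyl)-6,8-dimethoxy-4H-chromen-4-one | COc1cccc(-c2cc(=O)c3c(OCc4ccccc4)c(OC)c(OCc4ccccc4)c(OC)c3o2)c1OC | intermediate
10 | 2-(2,3-dimethoxyphenyl)-5,7-dihydroxy-6,8-dimethoxy-4H-chromen-4-one | COc1cccc(-c2cc(=O)c3c(O)c(OC)c(O)c(OC)c3o2)c1OC | target

## Step count and risks

Total: 6 steps. Longest linear sequence: 6 steps, from 1 to 10; compounds 4, 6 and 7 are bought.

**Step 4 (key step).** Oxidative addition to the electron-rich, ortho-substituted bromide may be slowed further by CO binding to palladium. The enolate may reach the metal before CO does, giving direct α-arylation. The amide base may capture the aroyl–palladium species. Fallback, from 5 back to 8: 5 is O-acylated with commercial 2,3-dimethoxybenzoyl chloride (pyridine, catalytic 4-dimethylaminopyridine, CH2Cl2) to 2-acetyl-3,5-bis(benzyloxy)-4,6-dimethoxyphenyl 2,3-dimethoxybenzoate F1. KOH in pyridine at 50 °C then brings about the Baker–Venkataraman O-to-C acyl shift to 8. C2 then comes from the acid chloride instead of CO, at the cost of one extra step.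

**Step 2.** Reductive loss of bromine may compete with substitution, and the trisodium salt may be oxidised or poorly soluble, because three phenoxides make this ring far richer than the usual bromophenol substrates. Fallback, from 1 back to 10, with the methoxylation moved to the flavone stage:
- 1 is benzylated with 4 (K2CO3, DMF) to 1-[2,4-bis(benzyloxy)-6-hydroxyphenyl]ethan-1-one F2.
- The same carbonylative coupling with 6 and 7 gives 1-[2,4-bis(benzyloxy)-6-hydroxyphenyl]-3-(2,3-dimethoxyphenyl)propane-1,3-dione F3.
- NaOAc in AcOH closes ring C to 5,7-bis(benzyloxy)-2-(2,3-dimethoxyphenyl)-4H-chromen-4-one F4.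
- Hydrogenolysis gives 2-(2,3-dimethoxyphenyl)-5,7-dihydroxy-4H-chromen-4-one F5.
- Br2 (2 equiv) in AcOH brominates C6 and C8 to 6,8-dibromo-2-(2,3-dimethoxyphenyl)-5,7-dihydroxy-4H-chromen-4-one F6.
- NaOMe and CuBr in DMF–MeOH then give 10.

The 6,8-dibromo-5,7-dihydroxyflavone class is an established substrate for this exchange, and the step count is unchanged. The price is that the bromination must choose ring A over ring B and C3, which is why this order is kept in reserve.

**Step 3.** Alkylation may run on to the tris-ether or stall at the mono-ether, giving a mixture, if the hydrogen bond does not discriminate sharply enough in this crowded triol. Fallback, from 3 back to 5: exhaustive benzylation (excess 4, K2CO3, DMF, 60 °C) gives 1-[2,4,6-tris(benzyloxy)-3,5-dimethoxyphenyl]ethan-1-one F7. One of the two equivalent ortho benzyl ethers is then removed by chelation-controlled cleavage with BCl3 (1.1 equiv, CH2Cl2, −78 °C), which acts at the ether next to the carbonyl and gives 5.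

**Step 5.** The benzyl ether on the C5 oxygen may be partly lost under the hot acidic medium, giving a mixture, and the diketone may undergo retro-Claisen cleavage before the hindered phenol closes. Fallback, from 8 back to 10, with the order of the last two operations reversed: hydrogenolysis of 8 (H2, 10% Pd/C, EtOAc) gives 1-(2,3-dimethoxyphenyl)-3-(2,4,6-trihydroxy-3,5-dimethoxyphenyl)propane-1,3-dione F8, handled under inert gas. Its ring A is symmetric, so closure through either ortho hydroxyl with HCl in MeOH at reflux gives 10 directly.

## Further compounds

F1 | step 4 | 2-acetyl-3,5-bis(benzyloxy)-4,6-dimethoxyphenyl 2,3-dimethoxybenzoate | CC(=O)c1c(OC(=O)c2cccc(OC)c2OC)c(OC)c(OCc2ccccc2)c(OC)c1OCc1ccccc1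
F2 | step 2 | 1-[2,4-bis(benzyloxy)-6-hydroxyphenyl]ethan-1-one | CC(=O)c1c(O)cc(OCc2ccccc2)cc1OCc1ccccc1
F3 | step 2 | 1-[2,4-bis(benzyloxy)-6-hydroxyphenyl]-3-(2,3-dimethoxyphenyl)propane-1,3-dione | COc1cccc(C(=O)CC(=O)c2c(O)cc(OCc3ccccc3)cc2OCc2ccccc2)c1OC
F4 | step 2 | 5,7-bis(benzyloxy)-2-(2,3-dimethoxyphenyl)-4H-chromen-4-one | COc1cccc(-c2cc(=O)c3c(OCc4ccccc4)cc(OCc4ccccc4)cc3o2)c1OC
F5 | step 2 | 2-(2,3-dimethoxyphenyl)-5,7-dihydroxy-4H-chromen-4-one | COc1cccc(-c2cc(=O)c3c(O)cc(O)cc3o2)c1OC
F6 | step 2 | 6,8-dibromo-2-(2,3-dimethoxyphenyl)-5,7-dihydroxy-4H-chromen-4-one | COc1cccc(-c2cc(=O)c3c(O)c(Br)c(O)c(Br)c3o2)c1OC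
F7 | step 3 | 1-[2,4,6-tris(benzyloxy)-3,5-dimethoxyphenyl]ethan-1-one | CC(=O)c1c(OCc2ccccc2)c(OC)c(OCc2ccccc2)c(OC)c1OCc1ccccc1
F8 | step 5 | 1-(2,3-dimethoxyphenyl)-3-(2,4,6-trihydroxy-3,5-dimethoxyphenyl)propane-1,3-dione | COc1cccc(C(=O)CC(=O)c2c(O)c(OC)c(O)c(OC)c2O)c1OC
A1 | alternative 1 | 7-tert-butoxy-2-(2,3-dimethoxyphenyl)-5,8-dihydroxy-6-methoxy-4H-chromen-4-one | COc1cccc(-c2cc(=O)c3c(O)c(OC)c(OC(C)(C)C)c(O)c3o2)c1OC
A2 | alternative 1 | 2-tert-butoxy-4-[6-(2,3-dimethoxyphenyl)-4-oxo-4H-pyran-3-yl]-4-hydroxy-3-methoxycyclobut-2-en-1-one (racemic) | COc1cccc(-c2cc(=O)c(C3(O)C(OC)=C(OC(C)(C)C)C3=O)co2)c1OC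
A3 | alternative 1 | 3-tert-butoxy-4-methoxycyclobut-3-ene-1,2-dione | COC1=C(OC(C)(C)C)C(=O)C1=O
A4 | alternative 2 | 7-(benzyloxy)-2-(2,3-dimethoxyphenyl)-5,8-dihydroxy-6-methoxy-4H-chromen-4-one | COc1cccc(-c2cc(=O)c3c(O)c(OC)c(OCc4ccccc4)c(O)c3o2)c1OC
A5 | alternative 2 | 1-[4-(benzyloxy)-2,5-dihydroxy-3-methoxyphenyl]-3-(2,3-dimethoxyphenyl)propane-1,3-dione | COc1cccc(C(=O)CC(=O)c2cc(O)c(OCc3ccccc3)c(OC)c2O)c1OC
A6 | alternative 3 | 3-(2,3-dimethoxyphenyl)-1-[2,4,6-tris(benzyloxy)-3,5-dimethoxyphenyl]prop-2-yn-1-one | COc1cccc(C#CC(=O)c2c(OCc3ccccc3)c(OC)c(OCc3ccccc3)c(OC)c2OCc2ccccc2)c1OC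
A7 | alternative 3 | 1,3,5-tris(benzyloxy)-2-iodo-4,6-dimethoxybenzene | COc1c(OCc2ccccc2)c(I)c(OCc2ccccc2)c(OC)c1OCc1ccccc1
A8 | alternative 3 | 1-ethynyl-2,3-dimethoxybenzene | C#Cc1cccc(OC)c1OC
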